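The route rests on cutting the C6–O bond of the cis C1–OH/C6–OH pair, which leads back to an achiral para-quinol. In its cyclohexa-2,5-dienone ring, C1 (carrying OH and C7H2OBz) is prochiral and the C2=C3 and C6=C5 enone arms are enantiotopic. In the key step a phenylboronic acid tether on C1–OH, steered by a chiral amine–thiourea, delivers oxygen to C6 of one arm. This closes a cis-fused dioxaborolane and fixes C1 and C6 at once. The precursor, 4-(benzoyloxymethyl)-4-hydroxycyclohexa-2,5-dienone, is two steps from 4-hydroxybenzyl alcohol. Afterwards a diene/singlet-oxygen sequence installs the C5 and C2 oxygens and moves the unsaturation to C3=C4.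

Key step: step 3

Remark: target numbering is used for every intermediate (C1 = carbinol carbon bearing C7H2OBz, C2 = target carbonyl carbon, C5 = benzoate-bearing carbon, C6 = secondary carbinol carbon). Which pseudo-enantiomeric catalyst (quinine- or quinidine-derived) attacks the C6=C5 arm cannot be predicted for this substrate class; it is assumed to be settled by a two-catalyst screen, and the route is written for that catalyst.

Step 1
Reactants: 1 4-hydroxybenzyl alcohol; 2 vinyl benzoate
Product: 3 4-hydroxybenzyl benzoate
Conditions: immobilised Candida antarctica lipase B (Novozym 435), 2 (3 equiv), THF, 50 °C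
Reagents that add atoms: none
Why: Lipase-catalysed irreversible transesterification with an enol ester should benzoylate only the primary benzylic hydroxyl, because the enzyme does not accept the phenol and the neutral medium avoids phenoxide acylation and quinone-methide loss of the benzylic ester; no stereocentre is involved.

Step 2
Reactants: 3 4-hydroxybenzyl benzoate
Product: 4 4-(benzoyloxymethyl)-4-hydroxycyclohexa-2,5-dien-1-one (achiral para-quinol)
Conditions: PhI(OAc)2 (1.1 equiv), MeCN/H2O (3:1), 0 °C
Reagents that add atoms: water, O
Why: Hypervalent-iodine oxidative dearomatisation, in which the phenol exchanges onto iodine(III) and water attacks the para carbon, which carries C7 and so cannot rearomatise, should give the achiral para-quinol whose two enone arms are mirror images.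

Step 3
Reactants: 4 para-quinol; 5 phenylboronic acid
Product: 7 cis-fused phenylboronate of 4-(benzoyloxymethyl)-4,5-dihydroxycyclohex-2-en-1-one (C1 S; C6 S), via boronic hemiester 6 (not isolated)
Conditions: 5 (1.3 equiv), 9-amino-9-deoxy-epi-cinchona 3,5-bis(trifluoromethyl)phenyl thiourea (10–20 mol %), 4 Å MS, CH2Cl2, −20 °C → rt
Reagents that add atoms: none
Why: Proposed new method: the tertiary C1–OH condenses reversibly with 5 (sieves remove water) to hemiester 6; the quinuclidine nitrogen of the catalyst coordinates boron and makes the remaining B–OH oxygen nucleophilic while the thiourea hydrogen-bonds the dienone carbonyl, and this oxygen adds in an oxa-Michael fashion to C6, after which the enolate is protonated at C5. The closest known reaction types are the amine–thiourea-catalysed oxa-Michael addition of boronic acid hemiesters of γ-hydroxy enones and catalytic desymmetrisations of para-quinols by tethered oxygen nucleophiles; new is their combination on a tertiary quinol carbinol. The one ring formed, the 1,3,2-dioxaborolane (C1, O, B, O, C6), closes 5-exo-trig. C6 is set relative to C1 by the two-atom O–B–O tether, which reaches only the ring face carrying C1–O and so enforces the cis fusion, whereas the absolute configuration of C1 and C6 together is set by the catalyst's choice between the enantiotopic arms C6=C5 and C2=C3. The step therefore needs only enantiotopic-group selectivity from the catalyst; mono-addition is secured by the substrate, because the single hydroxyl is consumed in the tether and the second enone arm is left without an internal nucleophile.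

Step 4
Reactants: 7 cis-fused phenylboronate
Product: 9 (C1 S; C6 S)-4-(benzoyloxymethyl)-4,5-(isopropylidenedioxy)cyclohex-2-en-1-one, via free cis-diol 8 (not isolated)
Conditions: pinacol (1.5 equiv), CH2Cl2, rt; then Me2C(OMe)2 (5 equiv), PPTS (10 mol %), rt
Reagents that add atoms: 2,2-dimethoxypropane, COC(C)(C)OC
Why: Transesterification of the boronate onto pinacol followed by acid-catalysed ketalisation of the freed cis-1,2-diol (acetonide formation) should replace boron by a robust group without touching C1 or C6, and the absence of base and peroxide avoids retro-oxa-Michael opening and enone epoxidation.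

Step 5
Reactants: 9 acetonide enone
Product: 10 C4 allylic alcohol of 9 (C2=C3 retained; C4–OH expected cis to the dioxolane oxygens)
Conditions: NaBH4, CeCl3·7H2O, MeOH, −78 → −40 °C
Reagents that add atoms: none
Why: Luche reduction should give clean 1,2-reduction of the C4 carbonyl with benzoate and ketal intact; hydride is expected from the face opposite the dioxolane, but the C4 configuration is immaterial because C4 becomes sp2 in step 6.

Step 6
Reactants: 10 allylic alcohol
Product: 11 acetonide of (1S,6S)-1-(benzoyloxymethyl)cyclohexa-2,4-diene-1,6-diol
Conditions: Martin sulfurane (1.5 equiv), CH2Cl2, 0 °C → rt; used at once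
Reagents that add atoms: none
Why: Martin sulfurane dehydration, in which the C4 alkoxysulfonium ion loses a C5 hydrogen by E2 elimination, can give only the conjugated C2=C3–C4=C5 diene because C1 has no hydrogen and C3 is vinylic; C1 and C6 are untouched.

Step 7
Reactants: 11 diene acetonide
Product: 13 cis-2,5-diol (C3=C4; C2–OH and C5–OH both trans to the dioxolane oxygens), via endoperoxide 12 (not isolated)
Conditions: O2, tetraphenylporphyrin (cat.), visible light, CH2Cl2, −20 °C; then thiourea, MeOH, rt
Reagents that add atoms: dioxygen, O=O
Why: [4+2] cycloaddition of singlet oxygen to the s-cis ring diene should occur on the face opposite the dioxolane (its endo methyl shields the other face, C7H2OBz is pseudo-equatorial), which sets C5–O trans to C6–O as the target requires and C2–O on the same face, and thiourea then cleaves the O–O bond without affecting alkene, esters or ketal.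

Step 8
Reactants: 13 cis-2,5-diol; 14 benzoyl chloride
Product: 15 5-O-benzoate of 13 (C2–OH free)
Conditions: 14 (1.05 equiv), pyridine, CH2Cl2, −40 → 0 °C
Reagents that add atoms: none
Why: Pyridine-mediated acylation is expected to select the C5 hydroxyl, flanked only by C6–H, over the C2 hydroxyl, which lies next to the fully substituted C1 and cis to C7H2OBz; the C5 configuration is retained because only the O–H bond reacts.

Step 9
Reactants: 15 monobenzoate
Product: 16 zeylenone 1,6-O-acetonide (1S,5R,6S)
Conditions: Dess–Martin periodinane (1.3 equiv), CH2Cl2, rt
Reagents that add atoms: none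
Why: Dess–Martin oxidation should convert the hindered allylic C2 alcohol into the C2 enone under non-basic conditions, so the γ-hydrogen at C5 is not removed and the benzoates do not migrate; the C2 stereocentre is erased and C1, C5 and C6 are untouched.

Step 10
Reactants: 16 zeylenone acetonide
Product: 17 zeylenone, (1S,5R,6S)
Conditions: TFA/H2O (9:1), 0 °C
Reagents that add atoms: none
Why: Acid-catalysed hydrolysis of the isopropylidene ketal frees the cis C1/C6 diol; the esters should be stable to aqueous TFA at 0 °C, and acyl migration, which is base-promoted, should not compete.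

Compound list
1 | 4-hydroxybenzyl alcohol | OCc1ccc(O)cc1 | starting material
2 | vinyl benzoate | C=COC(=O)c1ccccc1 | starting material
3 | 4-hydroxybenzyl benzoate | O=C(OCc1ccc(O)cc1)c1ccccc1 | intermediate
4 | 4-(benzoyloxymethyl)-4-hydroxycyclohexa-2,5-dien-1-one | O=C1C=CC(O)(COC(=O)c2ccccc2)C=C1 | intermediate
5 | phenylboronic acid | OB(O)c1ccccc1 | starting material
6 | phenylboronic hemiester of 4 on the tertiary oxygen, C1–O–B(OH)Ph | O=C1C=CC(OB(O)c2ccccc2)(COC(=O)c2ccccc2)C=C1 | intermediate (not isolated)
7 | cis-fused 2-phenyl-1,3,2-dioxaborolane across C1–O/C6–O of 4-(benzoyloxymethyl)-4,5-dihydroxycyclohex-2-en-1-one (C1 S; C6 S) | O=C(OC[C@@]1(OB(c2ccccc2)O3)C=CC(=O)C[C@@H]13)c1ccccc1 | intermediate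
8 | (C1 S; C6 S)-4-(benzoyloxymethyl)-4,5-dihydroxycyclohex-2-en-1-one, cis-diol | O=C(OC[C@@]1(O)C=CC(=O)C[C@@H]1O)c1ccccc1 | intermediate (not isolated)
9 | acetonide of 8 | O=C(OC[C@@]1(OC(C)(C)O3)C=CC(=O)C[C@@H]13)c1ccccc1 | intermediate
10 | C4 allylic alcohol of 9 (C4–OH drawn cis to the dioxolane oxygens; the epimer would serve equally) | O=C(OC[C@@]1(OC(C)(C)O3)C=C[C@H](O)C[C@@H]13)c1ccccc1 | intermediate
11 | acetonide of (1S,6S)-1-(benzoyloxymethyl)cyclohexa-2,4-diene-1,6-diol | O=C(OC[C@@]1(OC(C)(C)O3)C=CC=C[C@@H]13)c1ccccc1 | intermediate
12 | 2,5-endoperoxide of 11, O–O bridge on the face opposite the dioxolane | O=C(OC[C@@]1(OC(C)(C)O3)[C@@H]4C=C[C@@H](OO4)[C@@H]13)c1ccccc1 | intermediate (not isolated)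
13 | acetonide cis-2,5-diol, C3=C4, both hydroxyls trans to the dioxolane oxygens | O=C(OC[C@@]1(OC(C)(C)O3)[C@@H](O)C=C[C@@H](O)[C@@H]13)c1ccccc1 | intermediate
14 | benzoyl chloride | O=C(Cl)c1ccccc1 | starting material
15 | 5-O-benzoate of 13 | O=C(OC[C@@]1(OC(C)(C)O3)[C@@H](O)C=C[C@@H](OC(=O)c4ccccc4)[C@@H]13)c1ccccc1 | intermediate
16 | zeylenone 1,6-O-acetonide | O=C(OC[C@@]1(OC(C)(C)O3)C(=O)C=C[C@@H](OC(=O)c4ccccc4)[C@@H]13)c1ccccc1 | intermediate
17 | zeylenone, (1S,5R,6S) | O=C(OC[C@@]1(O)C(=O)C=C[C@@H](OC(=O)c2ccccc2)[C@@H]1O)c1ccccc1 | target

Total step count: 10. Longest linear sequence: 10 steps (1 → 17).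

Steps most likely to fail

Step 3 (proposed new method). The tertiary carbinol may esterify with boron too slowly for the catalysed pathway to dominate. The catalyst may discriminate poorly between the two enone arms. Reversible ring opening through the achiral dienone may erode the enantiomeric purity. The fallback uses known chemistry and sets out from 4. A chiral BINOL-derived phosphoric acid (for example TRIP, 5–10 mol %) with isobutyraldehyde in CH2Cl2 should effect the established hemiacetalisation/oxa-Michael desymmetrisation of para-quinols. This forms the same C6–O bond with the same cis fusion and gives the 2-isopropyl-1,3-dioxolane acetal F1. Aqueous TFA then releases diol 8, where the fallback rejoins the route; 8 is ketalised to 9 as in the second stage of step 4.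

Step 6. The activated allylic C4–O bond may ionise and be captured by substitution or allylic transposition instead of eliminating, and the diene may dimerise by [4+2] cycloaddition during handling. The fallback sets out from 10. Methyl chloroformate and pyridine give the allylic methyl carbonate F2. Pd(PPh3)4 (5 mol %) in THF at 60 °C should then ionise it to a π-allyl palladium species, which undergoes β-hydride elimination from C5 to give diene 11 under neutral conditions. The fallback rejoins the route at 11, which is taken directly into step 7.

Step 8. The reagent may not distinguish the two secondary allylic hydroxyls well enough, giving the C2 ester or the diester. The fallback fixes the site by construction and sets out from 9. Soft enolisation (TMSOTf, Et3N, CH2Cl2, 0 °C) can only deprotonate C5, because C1 has no hydrogen, and gives the cross-conjugated trimethylsilyl dienol ether F3. Rubottom oxidation with dimethyldioxirane on the face opposite the dioxolane, then mild acid, gives the C5 α-hydroxy ketone F4 with C5–O trans to C6–O. Benzoyl chloride 14 and pyridine give the C5 benzoate F5. Nucleophilic epoxidation of C2=C3 (t-BuOOH, DBU), expected anti to the dioxolane, gives the epoxy ketone F6. Wharton transposition (N2H4·H2O, AcOH, MeOH, 0 °C) then gives the C2 allylic alcohol 15, where the fallback rejoins the route before step 9.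

Further compounds
F1 | step 3 | cis-fused 2-isopropyl-1,3-dioxolane acetal of diol 8 (isopropyl on the convex face) | O=C(OC[C@@]1(O[C@H](C(C)C)O3)C=CC(=O)C[C@@H]13)c1ccccc1
F2 | step 6 | C4 methyl carbonate of allylic alcohol 10 | O=C(OC[C@@]1(OC(C)(C)O3)C=C[C@H](OC(=O)OC)C[C@@H]13)c1ccccc1
F3 | step 8 | C4 trimethylsilyl dienol ether of 9 (C2=C3 and C4=C5) | O=C(OC[C@@]1(OC(C)(C)O3)C=CC(O[Si](C)(C)C)=C[C@@H]13)c1ccccc1
F4 | step 8 | C5 α-hydroxy ketone of 9 (C5–OH trans to C6–O) | O=C(OC[C@@]1(OC(C)(C)O3)C=CC(=O)[C@@H](O)[C@@H]13)c1ccccc1
F5 | step 8 | C5 benzoate of F4 | O=C(OC[C@@]1(OC(C)(C)O3)C=CC(=O)[C@@H](OC(=O)c4ccccc4)[C@@H]13)c1ccccc1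
F6 | step 8 | C2–C3 epoxide of F5 (epoxide anti to the dioxolane) | O=C(OC[C@@]1(OC(C)(C)O3)[C@H]4O[C@H]4C(=O)[C@@H](OC(=O)c5ccccc5)[C@@H]13)c1ccccc1
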